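The side chain (C1′ benzylic to C16′) is cut at C7′–C8′, where the C6′=C7′ alkene meets the C8′H2–C9′H2 bridge of the 1,5-diene. C8′ is carried as the terminal carbon of a conjugated dienol whose vinyl group is the only monosubstituted alkene present. In one flask 9-BBN turns that carbon into a nucleophile and masks the free C12′ hydroxyl. A B-alkyl Suzuki–Miyaura coupling then joins it to an (E)-iodoalkenyl acetate that already holds the hydroquinone ring (as its bis-silyl ether), C2′=C3′, the C5′ acetate and the C6′=C7′ geometry. The precursors are thus a triene alcohol and an alkenyl iodide; only fluoride desilylation follows.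

Key step: step 11

Assumption: the (R)-TRIP/Re-face relationship known for simple aromatic and unsaturated aldehydes is taken to hold for but-2-ynal and for the dienal, and the antipodal catalyst would be used if a trial showed the opposite sense.

Step 1
Reactants: 1 2,6-dimethylbenzene-1,4-diol
Product: 2 1,4-bis(triisopropylsilyloxy)-2,6-dimethylbenzene
Conditions: TIPSOTf, 2,6-lutidine, CH2Cl2, 0 °C to rt
Reagents that add atoms: triisopropylsilyl triflate, CC(C)[Si](OS(=O)(=O)C(F)(F)F)(C(C)C)C(C)C
Why: Silyl ether formation with the reactive triflate should cap both phenols, including the one flanked by two methyl groups, and aryl TIPS ethers resist organoaluminium reagents, zirconium hydride and aqueous phosphate yet fall to fluoride.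

Step 2
Reactants: 2 1,4-bis(triisopropylsilyloxy)-2,6-dimethylbenzene
Product: 3 2-(bromomethyl)-6-methyl-1,4-bis(triisopropylsilyloxy)benzene
Conditions: NBS (1 equiv), AIBN (cat.), PhCF3, reflux
Reagents that add atoms: N-bromosuccinimide, O=C1CCC(=O)N1Br
Why: In this Wohl–Ziegler radical bromination the two methyl groups are equivalent by symmetry, so one equivalent of NBS in a non-polar solvent should give a single monobromide while the bulky silyl groups shield the ring positions from ionic bromination.

Step 3
Reactants: 4 but-2-ynal; 5 allenylboronic acid pinacol ester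
Product: 6 (4S)-hepta-1,5-diyn-4-ol
Conditions: (S)-TRIP [(S)-3,3′-bis(2,4,6-triisopropylphenyl)-BINOL hydrogen phosphate, 10 mol %], 4 Å MS, toluene, −20 °C; aq work-up
Reagents that add atoms: none
Why: In this chiral phosphoric acid catalysed propargylboration the allenylboronate adds through a closed six-membered SE2′ transition state, and the (S)-catalyst, hydrogen-bonded to a boronate oxygen and the formyl hydrogen, should expose the Si face of 4, which sets C5′ as S.

Step 4
Reactants: 6 (4S)-hepta-1,5-diyn-4-ol; 3 2-(bromomethyl)-6-methyl-1,4-bis(triisopropylsilyloxy)benzene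
Product: 8 (4S,6E)-6-methyl-8-[3-methyl-2,5-bis(triisopropylsilyloxy)phenyl]oct-6-en-2-yn-4-ol, via alkenylalane 7 (not isolated)
Conditions: AlMe3 (3.3 equiv), Cp2ZrCl2 (25 mol %), CH2Cl2, 0 °C to rt; then 3, Pd(PPh3)4 (5 mol %), THF, rt; aq work-up
Reagents that add atoms: trimethylaluminium, C[Al](C)C
Why: Zirconium-catalysed syn methylalumination (Negishi carboalumination) should occur only at the terminal alkyne and fix the E geometry of C2′=C3′, and the alkenylalane then couples with the benzylic bromide under zerovalent palladium with retention (Negishi-type alkenyl–benzyl coupling).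

Step 5
Reactants: 8 (4S,6E)-6-methyl-8-[3-methyl-2,5-bis(triisopropylsilyloxy)phenyl]oct-6-en-2-yn-4-ol
Product: 11 (2E,4S,6E)-2-iodo-6-methyl-8-[3-methyl-2,5-bis(triisopropylsilyloxy)phenyl]octa-2,6-dien-4-ol, via aluminium alkoxide 9 (not isolated), via alkenylzirconocene 10 (not isolated)
Conditions: i-Bu2AlH (1 equiv), THF, 0 °C; Cp2ZrHCl (1.8 equiv), THF, rt to 40 °C, dark; I2, −78 to 0 °C
Reagents that add atoms: iodine, [I][I]; for intermediates 9 and 10 only: diisobutylaluminium hydride, CC(C)C[AlH]CC(C)C, and Cp2ZrHCl, [H][Zr](Cl)(C1C=CC=C1)C1C=CC=C1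
Why: In this hydrozirconation–iodinolysis the hydroxyl is first capped as a bulky aluminium alkoxide, Cp2ZrHCl then adds syn to C6′≡C7′ and (equilibrated by excess reagent) settles zirconium on the less hindered methyl-bearing C7′, and iodine replaces it with retention to give the E iodide.

Step 6
Reactants: 11 (2E,4S,6E)-2-iodo-6-methyl-8-[3-methyl-2,5-bis(triisopropylsilyloxy)phenyl]octa-2,6-dien-4-ol
Product: 12 (2E,4S,6E)-2-iodo-6-methyl-8-[3-methyl-2,5-bis(triisopropylsilyloxy)phenyl]octa-2,6-dien-4-yl acetate
Conditions: Ac2O, Et3N, DMAP (cat.), CH2Cl2, 0 °C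
Reagents that add atoms: acetic anhydride, CC(=O)OC(C)=O
Why: DMAP-catalysed acylation of the only free hydroxyl installs the C5′ acetate at oxygen and leaves the stereocentre untouched.

Step 7
Reactants: 13 3-methylbut-2-en-1-ol (prenol)
Product: 14 methyl 3-methylbut-2-en-1-yl carbonate
Conditions: ClCO2Me, pyridine, CH2Cl2, 0 °C
Reagents that add atoms: methyl chloroformate, COC(=O)Cl
Why: O-acylation of the primary allylic alcohol by the chloroformate provides the carbonate leaving group that the next step needs.

Step 8
Reactants: 14 methyl 3-methylbut-2-en-1-yl carbonate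
Product: 15 4,4,5,5-tetramethyl-2-(2-methylbut-3-en-2-yl)-1,3,2-dioxaborolane
Conditions: B2pin2, CuCl (5 mol %), Xantphos (5 mol %), KOt-Bu (10 mol %), THF, rt
Reagents that add atoms: bis(pinacolato)diboron, CC1(C)OB(OC1(C)C)B1OC(C)(C)C(C)(C)O1
Why: In this copper-catalysed gamma-selective (SN2′) allylic borylation, borylcupration places boron on the dimethyl-substituted carbon and beta-elimination of the carbonate releases the tertiary allylboronate.

Step 9
Reactants: 16 acrolein; 17 2-(triphenylphosphoranylidene)propanal
Product: 18 (2E)-2-methylpenta-2,4-dienal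
Conditions: 16 (3 equiv), BHT (trace), CH2Cl2, 40 °C, sealed vessel
Reagents that add atoms: none
Why: Wittig olefination by a stabilised formyl ylide is E-selective, and excess acrolein keeps the less electrophilic product aldehyde from reacting further.

Step 10
Reactants: 18 (2E)-2-methylpenta-2,4-dienal; 15 4,4,5,5-tetramethyl-2-(2-methylbut-3-en-2-yl)-1,3,2-dioxaborolane
Product: 19 (3E,5R)-4,8-dimethylnona-1,3,7-trien-5-ol
Conditions: (R)-TRIP (10 mol %), 4 Å MS, toluene, −20 to 0 °C; aq work-up
Reagents that add atoms: none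
Why: In this chiral phosphoric acid catalysed allylboration the tertiary boronate reacts through a chair SE2′ transition state, so its unsubstituted terminus bonds to the carbonyl carbon and a linear prenyl group results, and the (R)-catalyst should direct attack to the Re face of 18, which sets C12′ as R.

Step 11
Reactants: 19 (3E,5R)-4,8-dimethylnona-1,3,7-trien-5-ol; 12 (2E,4S,6E)-2-iodo-6-methyl-8-[3-methyl-2,5-bis(triisopropylsilyloxy)phenyl]octa-2,6-dien-4-yl acetate
Product: 21 (2E,5S,6E,10E,12R)-12-hydroxy-3,7,11,15-tetramethyl-1-[3-methyl-2,5-bis(triisopropylsilyloxy)phenyl]hexadeca-2,6,10,14-tetraen-5-yl acetate, via B-alkyl-9-BBN borinate 20 (not isolated)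
Conditions: 19 (1.3 equiv), 9-BBN (2.2 equiv per 19), THF, 0 °C to rt; then 3 M aq K3PO4, 12, PdCl2(dppf) (5 mol %), AsPh3 (10 mol %), DMF, rt
Reagents that add atoms: 9-borabicyclo[3.3.1]nonane, [H]B1C2CCCC1CCC2 (boron enters intermediate 20 only; hydrogen alone stays in 21)
Why: 9-BBN adds to the C8′=C9′ vinyl group of 19 by four-centre syn addition with boron on terminal C8′, while a second equivalent turns the C12′ hydroxyl into a borinate that water later releases, so no protecting group is spent. Base then forms the borate of 20, zerovalent palladium inserts into the C7′–iodine bond of 12 with retention, the primary alkyl group passes from boron to palladium and reductive elimination forges C7′–C8′; the closest known reaction type is the B-alkyl Suzuki–Miyaura coupling of a homoallylic 9-BBN borane and an alkenyl iodide. No ring is closed and no stereocentre is created: C5′ and C12′ are spectators, and the E geometries of C6′=C7′ and C10′=C11′ are carried over from 12 and 19. The step needs chemoselective hydroboration (secured by the steric gap between the vinyl group and the trisubstituted C10′=C11′ and C14′=C15′ alkenes), boron placement at the terminus and not at allylic C9′ (secured by the bulk of 9-BBN), and insertion into the carbon–iodine bond ahead of ionisation of the C5′ acetate (secured by the much faster reaction of the alkenyl iodide and by the hindered secondary, trisubstituted allyl system at room temperature). The chelating dppf ligand favours reductive elimination over beta-hydride loss, AsPh3 speeds transmetalation, and aqueous phosphate at room temperature should spare the acetate and the aryl TIPS ethers.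

Step 12
Reactants: 21 (2E,5S,6E,10E,12R)-12-hydroxy-3,7,11,15-tetramethyl-1-[3-methyl-2,5-bis(triisopropylsilyloxy)phenyl]hexadeca-2,6,10,14-tetraen-5-yl acetate
Product: 22 (2E,5S,6E,10E,12R)-1-(2,5-dihydroxy-3-methylphenyl)-12-hydroxy-3,7,11,15-tetramethylhexadeca-2,6,10,14-tetraen-5-yl acetate (CNP0252507.1)
Conditions: TBAF (2.5 equiv), AcOH (3 equiv), THF, 0 °C to rt, argon, degassed work-up
Reagents that add atoms: none
Why: Fluoride-induced cleavage of the two aryl silyl ethers, buffered by acetic acid so that no phenoxide is exposed to oxidation and the acetate is neither cleaved nor moved, should release the hydroquinone.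

Compound list
1 | 2,6-dimethylbenzene-1,4-diol | Cc1cc(O)cc(C)c1O | starting material
2 | 1,4-bis(triisopropylsilyloxy)-2,6-dimethylbenzene | Cc1cc(O[Si](C(C)C)(C(C)C)C(C)C)cc(C)c1O[Si](C(C)C)(C(C)C)C(C)C | intermediate
3 | 2-(bromomethyl)-6-methyl-1,4-bis(triisopropylsilyloxy)benzene | BrCc1cc(O[Si](C(C)C)(C(C)C)C(C)C)cc(C)c1O[Si](C(C)C)(C(C)C)C(C)C | intermediate
4 | but-2-ynal | CC#CC=O | starting material
5 | allenylboronic acid pinacol ester | C=C=CB1OC(C)(C)C(C)(C)O1 | starting material
6 | (4S)-hepta-1,5-diyn-4-ol | CC#C[C@@H](O)CC#C | intermediate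
7 | (E)-alkenyl(dimethyl)alane, O-dimethylaluminium alkoxide, from 6 (not isolated) | C[Al](C)O[C@H](C#CC)C/C(C)=C/[Al](C)C | intermediate
8 | (4S,6E)-6-methyl-8-[3-methyl-2,5-bis(triisopropylsilyloxy)phenyl]oct-6-en-2-yn-4-ol | O[C@H](C#CC)C/C(C)=C/Cc1cc(O[Si](C(C)C)(C(C)C)C(C)C)cc(C)c1O[Si](C(C)C)(C(C)C)C(C)C | intermediate
9 | diisobutylaluminium alkoxide of 8 (not isolated) | CC(C)C[Al](CC(C)C)O[C@H](C#CC)C/C(C)=C/Cc1cc(O[Si](C(C)C)(C(C)C)C(C)C)cc(C)c1O[Si](C(C)C)(C(C)C)C(C)C | intermediate
10 | (E)-C7′-alkenylzirconocene chloride from 9 (not isolated; Cp rings drawn sigma-bonded) | CC(C)C[Al](CC(C)C)O[C@H](/C=C(\C)[Zr](Cl)(C1C=CC=C1)C1C=CC=C1)C/C(C)=C/Cc1cc(O[Si](C(C)C)(C(C)C)C(C)C)cc(C)c1O[Si](C(C)C)(C(C)C)C(C)C | intermediate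
11 | (2E,4S,6E)-2-iodo-6-methyl-8-[3-methyl-2,5-bis(triisopropylsilyloxy)phenyl]octa-2,6-dien-4-ol | O[C@H](/C=C(\C)I)C/C(C)=C/Cc1cc(O[Si](C(C)C)(C(C)C)C(C)C)cc(C)c1O[Si](C(C)C)(C(C)C)C(C)C | intermediate
12 | (2E,4S,6E)-2-iodo-6-methyl-8-[3-methyl-2,5-bis(triisopropylsilyloxy)phenyl]octa-2,6-dien-4-yl acetate | CC(=O)O[C@H](/C=C(\C)I)C/C(C)=C/Cc1cc(O[Si](C(C)C)(C(C)C)C(C)C)cc(C)c1O[Si](C(C)C)(C(C)C)C(C)C | intermediate
13 | 3-methylbut-2-en-1-ol | CC(C)=CCO | starting material
14 | methyl 3-methylbut-2-en-1-yl carbonate | COC(=O)OCC=C(C)C | intermediate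
15 | 4,4,5,5-tetramethyl-2-(2-methylbut-3-en-2-yl)-1,3,2-dioxaborolane | C=CC(C)(C)B1OC(C)(C)C(C)(C)O1 | intermediate
16 | acrolein | C=CC=O | starting material
17 | 2-(triphenylphosphoranylidene)propanal | CC(C=O)=P(c1ccccc1)(c1ccccc1)c1ccccc1 | starting material
18 | (2E)-2-methylpenta-2,4-dienal | C=C/C=C(\C)C=O | intermediate
19 | (3E,5R)-4,8-dimethylnona-1,3,7-trien-5-ol | C=C/C=C(\C)[C@H](O)CC=C(C)C | intermediate
20 | C8′-(9-BBN) borane, C12′-O-(9-BBN) borinate from 19 (not isolated) | B1(CC/C=C(\C)[C@H](OB2C3CCCC2CCC3)CC=C(C)C)C4CCCC1CCC4 | intermediate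
21 | (2E,5S,6E,10E,12R)-12-hydroxy-3,7,11,15-tetramethyl-1-[3-methyl-2,5-bis(triisopropylsilyloxy)phenyl]hexadeca-2,6,10,14-tetraen-5-yl acetate | CC(=O)O[C@H](/C=C(\C)CC/C=C(\C)[C@H](O)CC=C(C)C)C/C(C)=C/Cc1cc(O[Si](C(C)C)(C(C)C)C(C)C)cc(C)c1O[Si](C(C)C)(C(C)C)C(C)C | intermediate
22 | (2E,5S,6E,10E,12R)-1-(2,5-dihydroxy-3-methylphenyl)-12-hydroxy-3,7,11,15-tetramethylhexadeca-2,6,10,14-tetraen-5-yl acetate | CC(=O)O[C@H](/C=C(\C)CC/C=C(\C)[C@H](O)CC=C(C)C)C/C(C)=C/Cc1cc(O)cc(C)c1O | target

Total step count: 12. Longest linear sequence: 7 (steps 1, 2, 4, 5, 6, 11, 12).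

Steps most likely to fail

1. Step 10. The hindered tertiary boronate may add slowly, so that the uncatalysed background reaction competes and facial selectivity is poor. The fallback sets out from 18 and 15. They are combined without catalyst (toluene, rt to 50 °C) to give the racemic dienol F1. Oxidation with Dess–Martin periodinane buffered by NaHCO3 gives the dienone F2, which is kept cold and neutral to avoid migration of the C14′=C15′ alkene into conjugation. A Corey–Bakshi–Shibata reduction with (S)-Me-CBS and catecholborane (toluene, −78 °C) treats the alpha-methyl dienyl group as the large substituent. It should deliver the R alcohol, and the route is rejoined at 19.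

2. Step 11. Three processes may erode the coupling: ionisation of the allylic acetate by zerovalent palladium, base-induced loss of the acetate or of an aryl silyl group, and sluggish boron-to-palladium transfer. The fallback sets out from 20 (made from 19 as before) and 12, and replaces the nucleophile–electrophile union by a base-free union of two electrophiles. Oxidation of 20 with sodium perborate (NaBO3·4H2O, THF–water) gives the diol F3. Selective Appel iodination of its primary hydroxyl (I2, PPh3, imidazole, CH2Cl2, 0 °C) gives the homoallylic iodide F4. Nickel-catalysed reductive cross-electrophile coupling of F4 and 12 follows (NiCl2(dme), 4,4′-di-tert-butyl-2,2′-bipyridine, manganese powder, DMA, rt). The alkenyl iodide adds to zerovalent nickel and the C8′ radical is captured, which forms the same C7′–C8′ bond with retention and tolerates the free hydroxyl. The route is rejoined at 21.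

3. Step 3. Facial discrimination may be poor on the slim, rod-like alkynyl aldehyde. The fallback sets out from 4 and moves the control of C5′ to an enzymatic resolution. Zinc-mediated Barbier addition of propargyl bromide (THF, aq NH4Cl) gives the racemic diynol F5, and the carboalumination–benzylation of step 4 with 3 gives the racemic enynol F6. A triacylglycerol lipase (for example that of Burkholderia cepacia) with vinyl acetate in MTBE should acylate the enantiomer that places the propynyl group in the medium pocket. This gives the (S)-acetate F7 and leaves the (R)-alcohol F8, which is separated. Reductive removal of the acetyl group from F7 (i-Bu2AlH, CH2Cl2, −78 °C) rejoins the route at 8.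

Further compounds
F1 | step 10 | rac-(3E)-4,8-dimethylnona-1,3,7-trien-5-ol | C=C/C=C(\C)C(O)CC=C(C)C
F2 | step 10 | (3E)-4,8-dimethylnona-1,3,7-trien-5-one | C=C/C=C(\C)C(=O)CC=C(C)C
F3 | step 11 | (3E,5R)-4,8-dimethylnona-3,7-diene-1,5-diol | OCC/C=C(\C)[C@H](O)CC=C(C)C
F4 | step 11 | (5R,6E)-9-iodo-2,6-dimethylnona-2,6-dien-5-ol | ICC/C=C(\C)[C@H](O)CC=C(C)C
F5 | step 3 | rac-hepta-1,5-diyn-4-ol | CC#CC(O)CC#C
F6 | step 3 | rac-(6E)-6-methyl-8-[3-methyl-2,5-bis(triisopropylsilyloxy)phenyl]oct-6-en-2-yn-4-ol | OC(C#CC)C/C(C)=C/Cc1cc(O[Si](C(C)C)(C(C)C)C(C)C)cc(C)c1O[Si](C(C)C)(C(C)C)C(C)C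
F7 | step 3 | (4S,6E)-6-methyl-8-[3-methyl-2,5-bis(triisopropylsilyloxy)phenyl]oct-6-en-2-yn-4-yl acetate | CC(=O)O[C@H](C#CC)C/C(C)=C/Cc1cc(O[Si](C(C)C)(C(C)C)C(C)C)cc(C)c1O[Si](C(C)C)(C(C)C)C(C)C
F8 | step 3 | (4R,6E)-6-methyl-8-[3-methyl-2,5-bis(triisopropylsilyloxy)phenyl]oct-6-en-2-yn-4-ol | O[C@@H](C#CC)C/C(C)=C/Cc1cc(O[Si](C(C)C)(C(C)C)C(C)C)cc(C)c1O[Si](C(C)C)(C(C)C)C(C)C
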